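The route rests on cutting the C4–C4a bond of the upper flavan, so pyran ring C is the last ring made. The feature exploited is upper C4. It is bonded to two phloroglucinol-type arenes, C4a of ring A and C8' of ring D, and stands trans to the gallate on C3. Ionising this carbon before ring A is attached gives a cation stabilised by ring D. Gallate participation and allylic strain fix its geometry, and the tethered ring A closes ring C and sets C4 from either epimer. The precursor is an acyclic (2R,3R)-triol derivative: ring A aryl ether at C2, gallate at C3, benzylated epigallocatechin and a methoxy leaving group at C4.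

Key step: step 14

Remarks on the chemistry (one line each)
- Numbering: acyclic intermediates carry the flavan numbers of the carbons they become (C2 bears ring B, C3 the later gallate oxygen O3, C4 the later ring-junction carbon with oxygen O4); the lower flavan has benzo ring D, pyran ring F and aryl ring E with primed atoms; Bn = benzyl.
- Stereochemical bookkeeping: the target is 2R,3R,4R,2'R,3'R (upper unit 2,3-cis, 3,4-trans); a 2,3-cis flavan corresponds to a syn O1/O3 pair in the open chain, so an anti carbinol plus one inversion at C2 is required, and (R)-glyceraldehyde acetonide maps onto 3R.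
- Design: a free C4 carbinol beside a free C3 hydroxyl cannot be galloylated selectively and would release water on ionisation, so O4 is methylated in the flask in which it is formed; this leaves O3 as the only acylable oxygen and makes methanol the leaving group.
- Assumption: 5-bromobenzene-1,2,3-triol, (R)-glyceraldehyde acetonide (freshly distilled), 3,5-bis(benzyloxy)phenol, (−)-epigallocatechin and 3,4,5-tris(benzyloxy)benzoic acid are purchased.

Step 1
Reactants: 1 5-bromobenzene-1,2,3-triol
Product: 2 1,2,3-tris(benzyloxy)-5-bromobenzene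
Conditions: BnBr, K2CO3, DMF, argon, 60 °C
Reagents that add atoms: benzyl bromide BrCc1ccccc1
Why: Williamson ether synthesis, in which carbonate deprotonates the three acidic phenols for alkylation by the benzylic bromide while the aryl bromide needed for metallation is untouched.

Step 2
Reactants: 2 1,2,3-tris(benzyloxy)-5-bromobenzene; 3 (R)-glyceraldehyde acetonide
Product: 5 (S)-[(4R)-2,2-dimethyl-1,3-dioxolan-4-yl][3,4,5-tris(benzyloxy)phenyl]methanol (2,3-anti), via arylmagnesium bromide 4 (not isolated)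
Conditions: Mg turnings, I2 (cat.), THF, reflux; then 3, THF, −78 °C; aq. NH4Cl; chromatography
Reagents that add atoms: none
Why: Grignard 1,2-addition to an alpha-alkoxy aldehyde in coordinating THF should follow the polar Felkin–Anh model, the aryl group approaching anti to the dioxolane C–O bond to give mainly the 2,3-anti (2S) carbinol (the syn epimer is removed by chromatography), while C3 (R) is carried over from the chiral pool.

Step 3
Reactants: 5 anti carbinol; 6 3,5-bis(benzyloxy)phenol
Product: 7 (4R)-4-{(R)-[3,5-bis(benzyloxy)phenoxy][3,4,5-tris(benzyloxy)phenyl]methyl}-2,2-dimethyl-1,3-dioxolane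
Conditions: PPh3, DIAD, toluene, 0 °C to rt
Reagents that add atoms: none
Why: Mitsunobu etherification, in which the phenol displaces the activated C2 oxygen by SN2 with inversion, turning 2S into the 2R aryl ether syn to O3 as the 2,3-cis ring C requires, while the apolar solvent and the inductively withdrawing dioxolane next to C2 should suppress ionisation.

Step 4
Reactants: 7 aryl ether acetonide
Product: 8 (2R,3R)-3-[3,5-bis(benzyloxy)phenoxy]-3-[3,4,5-tris(benzyloxy)phenyl]propane-1,2-diol
Conditions: AcOH/THF/H2O (3:1:1), 50 °C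
Reagents that add atoms: none
Why: Acid-catalysed acetal hydrolysis, since the terminal isopropylidene acetal is far more labile to dilute acetic acid than the benzyl ethers or the C2 aryl ether, and no stereocentre is touched.

Step 5
Reactants: 8 diol
Product: 9 1,2-bis(tert-butyldimethylsilyl) ether of 8
Conditions: TBSOTf, 2,6-lutidine, CH2Cl2, 0 °C
Reagents that add atoms: tert-butyldimethylsilyl trifluoromethanesulfonate CC(C)(C)[Si](C)(C)OS(=O)(=O)C(F)(F)F
Why: Silyl ether formation with the reactive silyl triflate and a hindered pyridine base covers both the primary O4 and the crowded secondary O3 hydroxyl without affecting any stereocentre.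

Step 6
Reactants: 9 bis-silyl ether
Product: 10 (2R,3R)-3-[3,5-bis(benzyloxy)phenoxy]-2-(tert-butyldimethylsilyloxy)-3-[3,4,5-tris(benzyloxy)phenyl]propan-1-ol
Conditions: HF·pyridine, pyridine, THF, 0 °C
Reagents that add atoms: none
Why: Selective desilylation, because buffered fluoride attacks the unhindered primary silyl ether much faster than the secondary one flanked by C2, a standard steric differentiation.

Step 7
Reactants: 10 primary alcohol
Product: 11 (2S,3R)-3-[3,5-bis(benzyloxy)phenoxy]-2-(tert-butyldimethylsilyloxy)-3-[3,4,5-tris(benzyloxy)phenyl]propanal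
Conditions: Dess–Martin periodinane, CH2Cl2, 0 °C to rt
Reagents that add atoms: none
Why: Dess–Martin oxidation is base-free, tolerates polyalkoxyarenes that activated-sulfoxide oxidants could attack, and stops at the aldehyde, so neither epimerisation at C3 nor beta-elimination of the phenoxide should occur (the descriptor at C3 changes to S only because CHO now outranks C2).

Step 8
Reactants: 12 (−)-epigallocatechin
Product: 13 5,7,3',4',5'-penta-O-benzyl-(−)-epigallocatechin (2R,3R)
Conditions: BnBr, K2CO3, DMF, argon, 0 °C to rt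
Reagents that add atoms: benzyl bromide BrCc1ccccc1
Why: Williamson etherification under a weak base benzylates only the five phenols and leaves the secondary alcohol free, while exclusion of air and the low temperature guard against oxidation of the pyrogallol ring and epimerisation at C2.

Step 9
Reactants: 13 penta-O-benzyl-epigallocatechin
Product: 14 3,5,7,3',4',5'-hexa-O-benzyl-(−)-epigallocatechin
Conditions: NaH, BnBr, DMF, 0 °C to rt
Reagents that add atoms: benzyl bromide BrCc1ccccc1
Why: Williamson etherification of the remaining secondary alkoxide, which leaves the carbinol configuration untouched because only the O–H bond reacts.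

Step 10
Reactants: 14 hexa-O-benzyl-epigallocatechin
Product: 15 8-bromo-3,5,7,3',4',5'-hexa-O-benzyl-(−)-epigallocatechin
Conditions: NBS (1.0 equiv), CH2Cl2, −78 to 0 °C
Reagents that add atoms: N-bromosuccinimide O=C1CCC(=O)N1Br
Why: Electrophilic aromatic bromination, in which the phloroglucinol-type benzo ring is the most electron-rich arene and benzylated flavan-3-ols are known to take one equivalent of the reagent at C8 and not at C6, which is squeezed between two benzyloxy groups.

Step 11
Reactants: 15 8-bromide; 11 aldehyde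
Product: 18 8-[(2R,3R)-3-[3,5-bis(benzyloxy)phenoxy]-2-(tert-butyldimethylsilyloxy)-1-methoxy-3-[3,4,5-tris(benzyloxy)phenyl]propyl]-hexa-O-benzyl-(−)-epigallocatechin (both epimers at the methoxy carbon C4), via aryllithium 16 (not isolated), via lithium alkoxide 17 (not isolated)
Conditions: n-BuLi, THF, −78 °C; 11, −78 °C; MeOTf, −78 to −20 °C; aq. NaHCO3; Et3N-deactivated silica
Reagents that add atoms: methyl trifluoromethanesulfonate COS(=O)(=O)C(F)(F)F
Why: Bromine–lithium exchange and 1,2-addition of the aryllithium to the aldehyde form C4–C8' (such C8-lithiated benzylated flavans are known to add to alpha-oxygenated, beta-aryloxy carbonyl compounds), and O-methylation of the cold lithium alkoxide tags O4 before the silyl group can migrate, the new C4 centre being left uncontrolled because step 14 erases it.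

Step 12
Reactants: 18 silyl ether
Product: 19 C3 alcohol, 8-[(2R,3R)-3-[3,5-bis(benzyloxy)phenoxy]-2-hydroxy-1-methoxy-3-[3,4,5-tris(benzyloxy)phenyl]propyl]-hexa-O-benzyl-(−)-epigallocatechin (both C4 epimers)
Conditions: Bu4NF, AcOH (1:1), THF, rt; Et3N-deactivated silica
Reagents that add atoms: none
Why: Fluoride-mediated desilylation runs under essentially non-acidic conditions, so the acid-labile C4 methyl ether and the C2 aryl ether persist and O3 becomes the only free hydroxyl.

Step 13
Reactants: 19 C3 alcohol; 20 3,4,5-tris(benzyloxy)benzoic acid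
Product: 21 key precursor, the 3-O-[3,4,5-tris(benzyloxy)benzoyl] ester of 19 (2R,3R; both C4 epimers)
Conditions: DCC, DMAP (cat.), CH2Cl2, rt; Et3N-deactivated silica
Reagents that add atoms: none
Why: Steglich esterification acylates the single hydroxyl of the molecule with retention at C3, under conditions routinely used to galloylate the hindered 3-hydroxyl of benzylated flavans.

Step 14
Reactants: 21 key precursor
Product: 24 perbenzylated target, tetradeca-O-benzyl epigallocatechin 3-O-gallate-(4β→8)-epigallocatechin (2R,3R,4R,2'R,3'R), via benzylic cation 22 (not isolated), via dioxolanylium ion 23 (not isolated)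
Conditions: Me3SiOTf (0.2 equiv), 4 Å molecular sieves, CH2Cl2 (0.002 M, slow addition of 21), −78 to −40 °C; Et3N quench
Reagents that add atoms: none
Why: Me3SiOTf silylates the C4 methoxy group of either epimer and expels it, giving benzylic cation 22, delocalised into the 2,4,6-trioxygenated ring D, which the C3 gallate carbonyl caps reversibly as the trans-4,5-disubstituted 2-aryl-1,3-dioxolan-2-ylium ion 23; an ortho carbon of the 3,5-bis(benzyloxy)phenoxy ring then bonds to C4, and proton loss rearomatises ring A and regenerates the acid. The closest known reactions are the intramolecular Friedel–Crafts cyclisation of 1-aryl-3-aryloxypropyl cations to 4-arylchromans and the silyl-triflate-promoted C4 arylation of 4-alkoxy-3-acyloxyflavans, which runs through the same kind of cation and the same participation. Ring C closes in 6-exo-tet mode on 23 (6-exo-trig on 22) through a half-chair in which the incoming C4a is gauche to C2 and anti to O3. C4 is set as 4R by two elements that point the same way: backside opening of the C4–O bond of the trans ion 23, and allylic 1,3-strain in 22, which turns C3–H into the plane of the di-ortho-substituted ring D so that the tethered ring A and O3 lie on opposite faces; either way ring D ends trans to the gallate, and since both epimers of 21 lose their C4 configuration on ionisation the step is stereoconvergent. The step needs site selectivity for ionisation at C4 over the C2 benzylic aryl ether, secured by the three donor oxygens of ring D against one para donor on ring B and by the low temperature, and it needs ring closure to outrun intermolecular attack (C6', other ring A units) and five-membered closure by ring B, secured by high dilution and by the triply activated ring A. Regiochemistry on ring A is not an issue because its two ortho carbons are equivalent and its para carbon cannot reach C4.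

Step 15
Reactants: 24 perbenzylated target
Product: 25 epigallocatechin 3-O-gallate-(4β→8)-epigallocatechin (CNP0194932.2)
Conditions: H2 (1 atm), Pd(OH)2/C, THF/MeOH/H2O, rt; filtration under argon, lyophilisation
Reagents that add atoms: none
Why: Catalytic hydrogenolysis cleaves all fourteen O-benzyl groups under neutral conditions known to spare the gallate ester, the C2–O1 bonds and the interflavan bond of benzylated proanthocyanidins, and no stereocentre is affected.

Compound list
1 | 5-bromobenzene-1,2,3-triol | Oc1cc(Br)cc(O)c1O | starting material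
2 | 1,2,3-tris(benzyloxy)-5-bromobenzene | Brc1cc(OCc4ccccc4)c(OCc4ccccc4)c(OCc4ccccc4)c1 | intermediate
3 | (R)-glyceraldehyde acetonide | CC1(C)OC[C@H](C=O)O1 | starting material
4 | 3,4,5-tris(benzyloxy)phenylmagnesium bromide | Br[Mg]c1cc(OCc4ccccc4)c(OCc4ccccc4)c(OCc4ccccc4)c1 | intermediate
5 | (S)-[(4R)-2,2-dimethyl-1,3-dioxolan-4-yl][3,4,5-tris(benzyloxy)phenyl]methanol | CC1(C)OC[C@H]([C@@H](O)c2cc(OCc4ccccc4)c(OCc4ccccc4)c(OCc4ccccc4)c2)O1 | intermediate
6 | 3,5-bis(benzyloxy)phenol | Oc1cc(OCc2ccccc2)cc(OCc2ccccc2)c1 | starting material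
7 | (4R)-4-{(R)-[3,5-bis(benzyloxy)phenoxy][3,4,5-tris(benzyloxy)phenyl]methyl}-2,2-dimethyl-1,3-dioxolane | CC1(C)OC[C@H]([C@H](Oc2cc(OCc4ccccc4)cc(OCc4ccccc4)c2)c2cc(OCc4ccccc4)c(OCc4ccccc4)c(OCc4ccccc4)c2)O1 | intermediate
8 | (2R,3R)-3-[3,5-bis(benzyloxy)phenoxy]-3-[3,4,5-tris(benzyloxy)phenyl]propane-1,2-diol | OC[C@H]([C@H](Oc2cc(OCc4ccccc4)cc(OCc4ccccc4)c2)c2cc(OCc4ccccc4)c(OCc4ccccc4)c(OCc4ccccc4)c2)O | intermediate
9 | 1,2-bis(tert-butyldimethylsilyl) ether of 8 | CC(C)(C)[Si](C)(C)OC[C@H]([C@H](Oc2cc(OCc4ccccc4)cc(OCc4ccccc4)c2)c2cc(OCc4ccccc4)c(OCc4ccccc4)c(OCc4ccccc4)c2)O[Si](C)(C)C(C)(C)C | intermediate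
10 | (2R,3R)-3-[3,5-bis(benzyloxy)phenoxy]-2-(tert-butyldimethylsilyloxy)-3-[3,4,5-tris(benzyloxy)phenyl]propan-1-ol | OC[C@H]([C@H](Oc2cc(OCc4ccccc4)cc(OCc4ccccc4)c2)c2cc(OCc4ccccc4)c(OCc4ccccc4)c(OCc4ccccc4)c2)O[Si](C)(C)C(C)(C)C | intermediate
11 | (2S,3R)-3-[3,5-bis(benzyloxy)phenoxy]-2-(tert-butyldimethylsilyloxy)-3-[3,4,5-tris(benzyloxy)phenyl]propanal | O=C[C@H]([C@H](Oc2cc(OCc4ccccc4)cc(OCc4ccccc4)c2)c2cc(OCc4ccccc4)c(OCc4ccccc4)c(OCc4ccccc4)c2)O[Si](C)(C)C(C)(C)C | intermediate
12 | (−)-epigallocatechin | Oc1cc(O)c2c(c1)O[C@H](c1cc(O)c(O)c(O)c1)[C@H](O)C2 | starting material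
13 | 5,7,3',4',5'-penta-O-benzyl-(−)-epigallocatechin | O(Cc4ccccc4)c1cc(OCc4ccccc4)c2c(c1)O[C@H](c1cc(OCc4ccccc4)c(OCc4ccccc4)c(OCc4ccccc4)c1)[C@H](O)C2 | intermediate
14 | 3,5,7,3',4',5'-hexa-O-benzyl-(−)-epigallocatechin | O(Cc4ccccc4)c1cc(OCc4ccccc4)c2c(c1)O[C@H](c1cc(OCc4ccccc4)c(OCc4ccccc4)c(OCc4ccccc4)c1)[C@H](OCc4ccccc4)C2 | intermediate
15 | 8-bromo-hexa-O-benzyl-(−)-epigallocatechin | Brc1c(OCc4ccccc4)cc(OCc4ccccc4)c2c1O[C@H](c1cc(OCc4ccccc4)c(OCc4ccccc4)c(OCc4ccccc4)c1)[C@H](OCc4ccccc4)C2 | intermediate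
16 | 8-lithio-hexa-O-benzyl-(−)-epigallocatechin | [Li]c1c(OCc4ccccc4)cc(OCc4ccccc4)c2c1O[C@H](c1cc(OCc4ccccc4)c(OCc4ccccc4)c(OCc4ccccc4)c1)[C@H](OCc4ccccc4)C2 | intermediate
17 | lithium C4 alkoxide of the adduct (O3 silylated, both C4 epimers) | CC(C)(C)[Si](C)(C)O[C@H](C(O[Li])c2c(OCc4ccccc4)cc(OCc4ccccc4)c3c2O[C@H](c2cc(OCc4ccccc4)c(OCc4ccccc4)c(OCc4ccccc4)c2)[C@H](OCc4ccccc4)C3)[C@H](Oc2cc(OCc4ccccc4)cc(OCc4ccccc4)c2)c1cc(OCc4ccccc4)c(OCc4ccccc4)c(OCc4ccccc4)c1 | intermediate
18 | C4 methyl ether, O3 tert-butyldimethylsilyl ether (2R,3R; both C4 epimers) | CC(C)(C)[Si](C)(C)O[C@H](C(OC)c2c(OCc4ccccc4)cc(OCc4ccccc4)c3c2O[C@H](c2cc(OCc4ccccc4)c(OCc4ccccc4)c(OCc4ccccc4)c2)[C@H](OCc4ccccc4)C3)[C@H](Oc2cc(OCc4ccccc4)cc(OCc4ccccc4)c2)c1cc(OCc4ccccc4)c(OCc4ccccc4)c(OCc4ccccc4)c1 | intermediate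
19 | C4 methyl ether, free C3 alcohol (2R,3R; both C4 epimers) | O[C@H](C(OC)c2c(OCc4ccccc4)cc(OCc4ccccc4)c3c2O[C@H](c2cc(OCc4ccccc4)c(OCc4ccccc4)c(OCc4ccccc4)c2)[C@H](OCc4ccccc4)C3)[C@H](Oc2cc(OCc4ccccc4)cc(OCc4ccccc4)c2)c1cc(OCc4ccccc4)c(OCc4ccccc4)c(OCc4ccccc4)c1 | intermediate
20 | 3,4,5-tris(benzyloxy)benzoic acid | OC(=O)c1cc(OCc4ccccc4)c(OCc4ccccc4)c(OCc4ccccc4)c1 | starting material
21 | key precursor: acyclic 3-O-galloyl C4 methyl ether (2R,3R; both C4 epimers) | O=C(O[C@H](C(OC)c2c(OCc4ccccc4)cc(OCc4ccccc4)c3c2O[C@H](c2cc(OCc4ccccc4)c(OCc4ccccc4)c(OCc4ccccc4)c2)[C@H](OCc4ccccc4)C3)[C@H](Oc2cc(OCc4ccccc4)cc(OCc4ccccc4)c2)c1cc(OCc4ccccc4)c(OCc4ccccc4)c(OCc4ccccc4)c1)c1cc(OCc4ccccc4)c(OCc4ccccc4)c(OCc4ccccc4)c1 | intermediate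
22 | C4 benzylic cation (triflate) | O=C(O[C@H]([CH+]c2c(OCc4ccccc4)cc(OCc4ccccc4)c3c2O[C@H](c2cc(OCc4ccccc4)c(OCc4ccccc4)c(OCc4ccccc4)c2)[C@H](OCc4ccccc4)C3)[C@H](Oc2cc(OCc4ccccc4)cc(OCc4ccccc4)c2)c1cc(OCc4ccccc4)c(OCc4ccccc4)c(OCc4ccccc4)c1)c1cc(OCc4ccccc4)c(OCc4ccccc4)c(OCc4ccccc4)c1.[O-]S(=O)(=O)C(F)(F)F | intermediate
23 | trans-4,5-disubstituted 2-[3,4,5-tris(benzyloxy)phenyl]-1,3-dioxolan-2-ylium triflate | C5(c1cc(OCc4ccccc4)c(OCc4ccccc4)c(OCc4ccccc4)c1)=[O+][C@@H](c2c(OCc4ccccc4)cc(OCc4ccccc4)c3c2O[C@H](c2cc(OCc4ccccc4)c(OCc4ccccc4)c(OCc4ccccc4)c2)[C@H](OCc4ccccc4)C3)[C@H]([C@H](Oc2cc(OCc4ccccc4)cc(OCc4ccccc4)c2)c1cc(OCc4ccccc4)c(OCc4ccccc4)c(OCc4ccccc4)c1)O5.[O-]S(=O)(=O)C(F)(F)F | intermediate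
24 | perbenzylated target (2R,3R,4R,2'R,3'R) | O=C(O[C@@H]1[C@@H](c2c(OCc4ccccc4)cc(OCc4ccccc4)c3c2O[C@H](c2cc(OCc4ccccc4)c(OCc4ccccc4)c(OCc4ccccc4)c2)[C@H](OCc4ccccc4)C3)c2c(OCc4ccccc4)cc(OCc4ccccc4)cc2O[C@@H]1c1cc(OCc4ccccc4)c(OCc4ccccc4)c(OCc4ccccc4)c1)c1cc(OCc4ccccc4)c(OCc4ccccc4)c(OCc4ccccc4)c1 | intermediate
25 | epigallocatechin 3-O-gallate-(4β→8)-epigallocatechin (CNP0194932.2) | O=C(O[C@@H]1[C@@H](c2c(O)cc(O)c3c2O[C@H](c2cc(O)c(O)c(O)c2)[C@H](O)C3)c2c(O)cc(O)cc2O[C@@H]1c1cc(O)c(O)c(O)c1)c1cc(O)c(O)c(O)c1 | target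

Total step count: 15. Longest linear sequence: 12 (steps 1–7 and 11–15).

Steps most likely to fail

Step 14. The cation may be consumed by intermolecular arylation and oligomerisation, by proton loss from C3 to an enol gallate, or by five-membered closure onto ring B. Slow closure could also allow ionisation at C2 and erosion of its configuration. The fallback gives up the late ring closure and joins two preformed flavans by known chemistry. It sets out from 13, which is oxidised at C4 with DDQ in CH2Cl2 in the presence of 2-ethoxyethanol to give 5,7,3',4',5'-penta-O-benzyl-4β-(2-ethoxyethoxy)-epigallocatechin F1. Esterification of F1 with 20 (DCC, DMAP) gives its 3-O-[3,4,5-tris(benzyloxy)benzoyl] ester F2. F2 is then condensed with an excess of nucleophile 14 under Me3SiOTf in CH2Cl2 at −78 °C. The cyclic C4 cation, shielded on its lower face by the participating gallate, is arylated by C8 of 14 to give the 3,4-trans dimer, and the route is rejoined at 24.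

Step 11. The hindered aryllithium may deprotonate the aldehyde with loss of the phenoxide. The silyl group may migrate from O3 to O4 in the alkoxide, or capture of the crowded alkoxide by the methylating agent may be incomplete. The fallback drops the differentiation of O3 and O4 altogether. It sets out from 11 and 15: after the addition the alkoxide is quenched at −78 °C with AcOH to give the O3-silylated C4 carbinol F3. Bu4NF then frees the 3,4-diol F4. Exhaustive esterification with excess 20 (DCC, DMAP) gives the 3,4-di-O-[3,4,5-tris(benzyloxy)benzoyl] ester F5. In F5 the activated benzylic C4 ester serves as the leaving group and the C3 ester as the participating group, so treatment with Me3SiOTf as in step 14 should close ring C, and the route is rejoined at 24.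

Step 3. The activated electron-rich benzylic C2 centre may ionise partly, so that inversion is incomplete. The phenol may also react through carbon, or the hindered carbinol may react sluggishly. The fallback forms the C2–O–aryl link at the aryl carbon, with retention at C2. It sets out from 5, which is oxidised with Dess–Martin periodinane to the ketone [(4R)-2,2-dimethyl-1,3-dioxolan-4-yl][3,4,5-tris(benzyloxy)phenyl]methanone F6. Non-chelated Felkin–Anh hydride delivery with LiBH(s-Bu)3 in THF at −78 °C should give the 2,3-syn carbinol (R)-[(4R)-2,2-dimethyl-1,3-dioxolan-4-yl][3,4,5-tris(benzyloxy)phenyl]methanol F7. Buchwald–Hartwig-type C–O coupling of F7 with 1-bromo-3,5-bis(benzyloxy)benzene ([Pd(allyl)Cl]2, RockPhos, Cs2CO3, toluene, 90 °C) leaves the C2–O bond intact, and the route is rejoined at 7.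

Further compounds
F1 | step 14 | 5,7,3',4',5'-penta-O-benzyl-4β-(2-ethoxyethoxy)-epigallocatechin | O[C@@H]1[C@@H](OCCOCC)c2c(OCc4ccccc4)cc(OCc4ccccc4)cc2O[C@@H]1c1cc(OCc4ccccc4)c(OCc4ccccc4)c(OCc4ccccc4)c1
F2 | step 14 | 3-O-[3,4,5-tris(benzyloxy)benzoyl] ester of F1 | O=C(O[C@@H]1[C@@H](OCCOCC)c2c(OCc4ccccc4)cc(OCc4ccccc4)cc2O[C@@H]1c1cc(OCc4ccccc4)c(OCc4ccccc4)c(OCc4ccccc4)c1)c1cc(OCc4ccccc4)c(OCc4ccccc4)c(OCc4ccccc4)c1
F3 | step 11 | O3-silylated C4 carbinol (both C4 epimers) | CC(C)(C)[Si](C)(C)O[C@H](C(O)c2c(OCc4ccccc4)cc(OCc4ccccc4)c3c2O[C@H](c2cc(OCc4ccccc4)c(OCc4ccccc4)c(OCc4ccccc4)c2)[C@H](OCc4ccccc4)C3)[C@H](Oc2cc(OCc4ccccc4)cc(OCc4ccccc4)c2)c1cc(OCc4ccccc4)c(OCc4ccccc4)c(OCc4ccccc4)c1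
F4 | step 11 | acyclic 3,4-diol (both C4 epimers) | O[C@H](C(O)c2c(OCc4ccccc4)cc(OCc4ccccc4)c3c2O[C@H](c2cc(OCc4ccccc4)c(OCc4ccccc4)c(OCc4ccccc4)c2)[C@H](OCc4ccccc4)C3)[C@H](Oc2cc(OCc4ccccc4)cc(OCc4ccccc4)c2)c1cc(OCc4ccccc4)c(OCc4ccccc4)c(OCc4ccccc4)c1
F5 | step 11 | acyclic 3,4-di-O-[3,4,5-tris(benzyloxy)benzoyl] ester (both C4 epimers) | O=C(O[C@H](C(OC(=O)c1cc(OCc4ccccc4)c(OCc4ccccc4)c(OCc4ccccc4)c1)c2c(OCc4ccccc4)cc(OCc4ccccc4)c3c2O[C@H](c2cc(OCc4ccccc4)c(OCc4ccccc4)c(OCc4ccccc4)c2)[C@H](OCc4ccccc4)C3)[C@H](Oc2cc(OCc4ccccc4)cc(OCc4ccccc4)c2)c1cc(OCc4ccccc4)c(OCc4ccccc4)c(OCc4ccccc4)c1)c1cc(OCc4ccccc4)c(OCc4ccccc4)c(OCc4ccccc4)c1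
F6 | step 3 | [(4R)-2,2-dimethyl-1,3-dioxolan-4-yl][3,4,5-tris(benzyloxy)phenyl]methanone | CC1(C)OC[C@H](C(=O)c2cc(OCc4ccccc4)c(OCc4ccccc4)c(OCc4ccccc4)c2)O1
F7 | step 3 | (R)-[(4R)-2,2-dimethyl-1,3-dioxolan-4-yl][3,4,5-tris(benzyloxy)phenyl]methanol | CC1(C)OC[C@H]([C@H](O)c2cc(OCc4ccccc4)c(OCc4ccccc4)c(OCc4ccccc4)c2)O1
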